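Numbering: C1 carries OH and C7H2OBz; C2=C3 is the alkene; C4 carries OBz; C5 and C6 carry OH. Because C7 and the oxygen on C4 sit cis across the C2=C3 alkene, the cyclohexene is a masked 2-oxabicyclo[2.2.2]octenone whose lactone spans C1 and C4 and whose bridgehead is the C1 carbinol. One amine-catalysed asymmetric [4+2] of unprotected 3-hydroxy-2-pyrone with the symmetrical (E)-hex-3-ene-2,5-dione forms C1–C6 and C4–C5, closes the carbocycle and sets all four stereocentres, leaving trans acetyl groups on C5 and C6. Double Baeyer–Villiger oxidation, lactone opening with diol masking, reduction, dibenzoylation and acetal removal complete the synthesis.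

Key step: step 2

Assumption: of the two pseudo-enantiomeric cinchona amine–thiourea catalysts, the quinidine-derived one is taken to give the (1R,4R,5S,6S) adduct; if the first run shows the mirror-image series, the quinine-derived catalyst is used with nothing else changed.

Step 1
Reactants: 1 2,5-dimethylfuran
Product: 3 (E)-hex-3-ene-2,5-dione, via (Z)-hex-3-ene-2,5-dione 2 (not isolated)
Conditions: NBS (1.05 equiv), NaHCO3 (2 equiv), acetone/H2O (10:1), −15 °C; then pyridine (2 equiv), rt
Reagents that add atoms: water, O
Why: NBS-mediated oxidative ring opening of the 2,5-dialkylfuran (bromonium formation, addition of water, loss of HBr) unmasks the cis-enedione, which pyridine then isomerises by reversible conjugate addition–elimination to the more stable E isomer; no stereocentre is formed and the alkene geometry is set under thermodynamic control.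

Step 2
Reactants: 4 3-hydroxy-2H-pyran-2-one (3-hydroxy-2-pyrone); 3 (E)-hex-3-ene-2,5-dione
Product: 5 (1R,4R,5S,6S)-5,6-diacetyl-4-hydroxy-2-oxabicyclo[2.2.2]oct-7-en-3-one
Conditions: 9-amino(9-deoxy)epi-quinidine 3,5-bis(trifluoromethyl)phenyl thiourea (10 mol %), TBME, −20 °C
Reagents that add atoms: none
Why: The quinuclidine nitrogen deprotonates the 3-OH of 4 to an ammonium-bound dienolate while the thiourea hydrogen-bonds one acetyl carbonyl of 3, and an asynchronous [4+2] follows: vinylogous Michael attack of the pyrone C6 (future C4) on the enone β-carbon (future C5), then aldol attack of the resulting enolate carbon (future C6) on the pyranone C3 carbonyl (future C1). The closest known reaction type is the cinchona-amine-catalysed asymmetric Diels–Alder reaction of 3-hydroxy-2-pyrones with enones and other electron-poor alkenes. The only ring closed is the six-membered carbocycle C1–C6, formed in cycloaddition mode with the second bond made by a 6-exo-trig (enolexo) aldol; the lactone bridge is carried in intact from the pyrone. C1 and C4 are set together by the dienolate face that the catalyst leaves open, because both diene termini bond suprafacially; C5 and C6 are trans because the E alkene adds suprafacially, and their placement follows from the thiourea-bound acetyl (on future C6) lying under the diene next to the ammonium-bound oxygen, which turns the other acetyl (on future C5) toward the lactone. The step needs one π-face and one of the two trans orientations; the twofold symmetry of 3 removes any regiochemical question, the chiral pocket of the catalyst is relied on for both remaining choices, and the low temperature keeps the adduct from retro-aldol opening or loss of CO2.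

Step 3
Reactants: 5 (1R,4R,5S,6S)-5,6-diacetyl-4-hydroxy-2-oxabicyclo[2.2.2]oct-7-en-3-one
Product: 6 (1R,4R,5S,6R)-4-hydroxy-3-oxo-2-oxabicyclo[2.2.2]oct-7-ene-5,6-diyl diacetate
Conditions: mCPBA (5 equiv), TFA (1 equiv), CH2Cl2, 0 °C → rt, dark
Reagents that add atoms: mCPBA, O=C(OO)c1cccc(Cl)c1
Why: In this double Baeyer–Villiger oxidation each Criegee adduct should rearrange by migration of the secondary ring carbon in preference to methyl, with retention, so both acetyl groups become acetates without change at C5 or C6, while the ring alkene, flanked by two oxygenated bridgeheads, is electron-poor and is expected to resist the peracid under acid-accelerated conditions.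

Step 4
Reactants: 6 (1R,4R,5S,6R)-4-hydroxy-3-oxo-2-oxabicyclo[2.2.2]oct-7-ene-5,6-diyl diacetate
Product: 8 methyl (1R,4R,5R,6S)-1,4-dihydroxy-5,6-O-[(2S,3S)-2,3-dimethoxybutane-2,3-diyl]cyclohex-2-ene-1-carboxylate, via tetrol methyl ester 7 (not isolated)
Conditions: K2CO3 (0.1 equiv), MeOH, 0 °C → rt; then CSA (0.3 equiv), 2,2,3,3-tetramethoxybutane (1.5 equiv), reflux
Reagents that add atoms: methanol, CO; 2,2,3,3-tetramethoxybutane, COC(C)(OC)C(C)(OC)OC
Why: Zemplén-type transesterification opens the strained α-hydroxy lactone to the methyl ester and removes both acetates, and acid-catalysed transacetalisation then forms the butane-2,3-diacetal on the only trans vicinal diol (C5,C6), as with the trans diols of quinate and shikimate esters, leaving the C4 and C1 hydroxyls free; no ring stereocentre is touched and the two acetal carbons are set under thermodynamic control (trans-fused chair dioxane, both methoxy groups axial by the anomeric effect).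

Step 5
Reactants: 8 methyl (1R,4R,5R,6S)-1,4-dihydroxy-5,6-O-[(2S,3S)-2,3-dimethoxybutane-2,3-diyl]cyclohex-2-ene-1-carboxylate
Product: 9 (1S,4R,5R,6S)-1-(hydroxymethyl)-5,6-O-[(2S,3S)-2,3-dimethoxybutane-2,3-diyl]cyclohex-2-ene-1,4,5,6-tetrol
Conditions: NaBH4 (4 equiv), MeOH, 0 °C → rt
Reagents that add atoms: none
Why: Hydroxyl-assisted borohydride reduction of an α-hydroxy ester, as practised on the analogous diacetal-protected quinate, should give the C7 primary alcohol, the acetal and the isolated alkene being inert to hydride.

Step 6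
Reactants: 9 (1S,4R,5R,6S)-1-(hydroxymethyl)-5,6-O-[(2S,3S)-2,3-dimethoxybutane-2,3-diyl]cyclohex-2-ene-1,4,5,6-tetrol; 10 benzoyl chloride
Product: 11 the O4,O7-dibenzoate of 9, [(1S,4R,5R,6S)-4-(benzoyloxy)-1-hydroxy-5,6-O-[(2S,3S)-2,3-dimethoxybutane-2,3-diyl]cyclohex-2-en-1-yl]methyl benzoate
Conditions: BzCl (2.3 equiv), pyridine, DMAP (cat.), CH2Cl2, −20 → 0 °C
Reagents that add atoms: benzoyl chloride (10), O=C(Cl)c1ccccc1
Why: DMAP-catalysed acylation (nucleophilic acyl substitution) should esterify the primary C7 and the secondary allylic C4 hydroxyls, whereas the hindered tertiary C1 hydroxyl stays free and the C5,C6 oxygens are blocked in the acetal, so no choice among secondary hydroxyls is required.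

Step 7
Reactants: 11 the O4,O7-dibenzoate of 9
Product: 12 [(1S,4R,5S,6S)-4-(benzoyloxy)-1,5,6-trihydroxycyclohex-2-en-1-yl]methyl benzoate
Conditions: TFA/H2O (9:1), CH2Cl2, 0 °C → rt
Reagents that add atoms: none
Why: Acid hydrolysis of the diacetal should free the C5,C6 diol while the benzoates survive aqueous TFA, the oxygen substituents next to C1 and C4 disfavour allylic ionisation, and the short cold exposure limits acyl migration from O4 to the cis O5.

Compound list
1 | 2,5-dimethylfuran | Cc1ccc(C)o1 | starting material
2 | (Z)-hex-3-ene-2,5-dione | CC(=O)/C=C\C(C)=O | intermediate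
3 | (E)-hex-3-ene-2,5-dione | CC(=O)/C=C/C(C)=O | intermediate
4 | 3-hydroxy-2H-pyran-2-one (3-hydroxy-2-pyrone) | O=C1OC=CC=C1O | starting material
5 | (1R,4R,5S,6S)-5,6-diacetyl-4-hydroxy-2-oxabicyclo[2.2.2]oct-7-en-3-one (acetyl on the carbon next to the carbinol bridgehead points to the alkene, the other to the lactone) | O=C2[C@]1(O)[C@@H](C(C)=O)[C@H](C(C)=O)[C@H](O2)C=C1 | intermediate
6 | (1R,4R,5S,6R)-4-hydroxy-3-oxo-2-oxabicyclo[2.2.2]oct-7-ene-5,6-diyl diacetate | O=C2[C@]1(O)[C@@H](OC(C)=O)[C@H](OC(C)=O)[C@H](O2)C=C1 | intermediate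
7 | methyl (1R,4R,5R,6S)-1,4,5,6-tetrahydroxycyclohex-2-ene-1-carboxylate | COC(=O)[C@@]1(O)C=C[C@@H](O)[C@@H](O)[C@@H]1O | intermediate
8 | methyl (1R,4R,5R,6S)-1,4-dihydroxy-5,6-O-[(2S,3S)-2,3-dimethoxybutane-2,3-diyl]cyclohex-2-ene-1-carboxylate (trans-fused dioxane, both OMe axial) | COC(=O)[C@@]1(O)C=C[C@@H](O)[C@H]2O[C@](C)(OC)[C@@](C)(OC)O[C@H]12 | intermediate
9 | (1S,4R,5R,6S)-1-(hydroxymethyl)-5,6-O-[(2S,3S)-2,3-dimethoxybutane-2,3-diyl]cyclohex-2-ene-1,4,5,6-tetrol | OC[C@@]1(O)C=C[C@@H](O)[C@H]2O[C@](C)(OC)[C@@](C)(OC)O[C@H]12 | intermediate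
10 | benzoyl chloride | O=C(Cl)c1ccccc1 | starting material
11 | O4,O7-dibenzoate of 9, [(1S,4R,5R,6S)-4-(benzoyloxy)-1-hydroxy-5,6-O-[(2S,3S)-2,3-dimethoxybutane-2,3-diyl]cyclohex-2-en-1-yl]methyl benzoate | O=C(OC[C@@]1(O)C=C[C@@H](OC(=O)c3ccccc3)[C@H]2O[C@](C)(OC)[C@@](C)(OC)O[C@H]12)c1ccccc1 | intermediate
12 | [(1S,4R,5S,6S)-4-(benzoyloxy)-1,5,6-trihydroxycyclohex-2-en-1-yl]methyl benzoate | O=C(OC[C@@]1(O)C=C[C@@H](OC(=O)c2ccccc2)[C@@H](O)[C@@H]1O)c1ccccc1 | target

Total step count: 7. Longest linear sequence: 7 steps (1 → 3 → 5 → 6 → 8 → 9 → 11 → 12).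

Steps most likely to fail

Step 2. The catalyst may place the two acetyl groups the wrong way round relative to the lactone bridge, or may discriminate the two dienolate faces poorly. The fallback sets out from 3 and 4 and returns at 8. The cycloaddition is run with triethylamine as achiral base (CH2Cl2, 0 °C) to give the racemic adduct F1. Acylation of its bridgehead hydroxyl with (1S)-(−)-camphanoyl chloride (Et3N, DMAP, CH2Cl2) gives diastereomeric esters, from which the (1S)-camphanate of 5, F2, is separated by crystallisation or chromatography. The peracid oxidation of step 3 converts F2 into the camphanate diacetate F3. The conditions of step 4, with a full equivalent of K2CO3 in the first stage, then cleave camphanate, acetates and lactone together and give 8.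

Step 3. Epoxidation of the ring alkene may compete with the second, slower Criegee rearrangement. The fallback sets out from 5 and returns at 6. The oxidation is driven to completion with excess CF3CO3H (TFAA, urea·H2O2, Na2HPO4, CH2Cl2, 0 °C → rt), accepting epoxidation, to give the epoxy diacetate F4, with the oxirane expected on the less hindered lactone-side face. Cornforth deoxygenation (NaI, NaOAc, Zn dust, AcOH, 0 °C → rt; iodohydrin formation, then reductive elimination) restores the alkene and gives 6.

Step 4. Acetalisation may occur at one of the cis diol pairs, or the ester may relactonise under acid, so that the C5,C6 diol is not cleanly masked. The fallback sets out from 6 and returns at 12; it keeps the Baeyer–Villiger acetates as the C5,C6 protection. NaBH4 (THF/EtOH, −20 °C) reduces only the strained α-hydroxy lactone to give the diacetate triol F5. BzCl/pyridine at −20 °C acylates the primary and allylic hydroxyls to give the dibenzoate diacetate F6. HCl in MeOH (from AcCl, 0 °C) removes the acetates faster than the benzoates and gives 12.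

Further compounds
F1 | step 2 | racemic 5,6-diacetyl-4-hydroxy-2-oxabicyclo[2.2.2]oct-7-en-3-one (5 together with its mirror image) | O=C2[C@]1(O)[C@@H](C(C)=O)[C@H](C(C)=O)[C@H](O2)C=C1.O=C2[C@@]1(O)[C@H](C(C)=O)[C@@H](C(C)=O)[C@@H](O2)C=C1
F2 | step 2 | (1S)-camphanate of 5 (ester at the bridgehead oxygen) | O=C2[C@]1(OC(=O)[C@@]34CC[C@@](C)(C(=O)O3)C4(C)C)[C@@H](C(C)=O)[C@H](C(C)=O)[C@H](O2)C=C1
F3 | step 2 | (1S)-camphanate of 6 (ester at the bridgehead oxygen) | O=C2[C@]1(OC(=O)[C@@]34CC[C@@](C)(C(=O)O3)C4(C)C)[C@@H](OC(C)=O)[C@H](OC(C)=O)[C@H](O2)C=C1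
F4 | step 3 | 7,8-epoxide of 6, oxirane oxygen on the lactone-side face | O=C2[C@]1(O)[C@@H](OC(C)=O)[C@H](OC(C)=O)[C@H](O2)[C@@H]3O[C@H]13
F5 | step 4 | 5,6-di-O-acetyl-1-(hydroxymethyl)cyclohex-2-ene-1,4,5,6-tetrol with the ring configuration of 12 | OC[C@@]1(O)C=C[C@@H](O)[C@@H](OC(C)=O)[C@@H]1OC(C)=O
F6 | step 4 | 5,6-di-O-acetate of 12 | O=C(OC[C@@]1(O)C=C[C@@H](OC(=O)c2ccccc2)[C@@H](OC(C)=O)[C@@H]1OC(C)=O)c1ccccc1
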